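**Retrosynthetic overview**
1. Cut the aryl C3–O bond of ring B, not the acyl C–O bond. This gives 2,4-dihydroxy-6-propylbenzoic acid (its C3–H) and bis(2,4-dimethoxy-6-pentylbenzoyl) peroxide as the aroyloxy donor.
2. The peroxide comes from 2,4-dimethoxy-6-pentylbenzoic acid and H2O2 by carbodiimide dehydration.
3. That acid comes from 1,3-dimethoxy-5-pentylbenzene by para-selective bromination, Br/Li exchange and CO2.
4. The ring B acid comes from 5-propylresorcinol and a magnesium methyl carbonate CO2 donor.
5. No ring is built, since both benzene rings are bought. Ring A is finished first, ring B second, and they are joined in the last step.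

Assumption: the SMILES holds no stereocentre and no stereogenic double bond, so the target is achiral and no asymmetric step is needed; compounds 1 and 9 are taken as catalogue chemicals.

**Step 1**
Reactants: 1 1,3-dimethoxy-5-pentylbenzene (olivetol dimethyl ether)
Product: 2 2-bromo-1,5-dimethoxy-3-pentylbenzene
Conditions: NBS (1.02 equiv), MeCN, 0 °C to rt, 1 h
Reagents that add atoms: N-bromosuccinimide, O=C1CCC(=O)N1Br
Why: In this electrophilic aromatic bromination, NBS in MeCN attacks 3,5-dimethoxyalkylbenzenes para to one methoxy group and ortho to the other, not at the crowded carbon between the two methoxy groups, and one equivalent stops at the monobromide.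

**Step 2**
Reactants: 2 2-bromo-1,5-dimethoxy-3-pentylbenzene
Product: 5 2,4-dimethoxy-6-pentylbenzoic acid, via aryllithium 3 (not isolated), via lithium carboxylate 4 (not isolated)
Conditions: n-BuLi (1.05 equiv), THF, −78 °C, 30 min; CO2 (dry gas), −78 to 0 °C; 1 M HCl
Reagents that add atoms: carbon dioxide, O=C=O
Why: Halogen–lithium exchange followed by carboxylation fixes the carboxyl group exactly where the bromine sat, whereas direct lithiation of 1 would go between the methoxy groups.

**Step 3**
Reactants: 5 2,4-dimethoxy-6-pentylbenzoic acid (2 equiv per product)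
Product: 8 bis(2,4-dimethoxy-6-pentylbenzoyl) peroxide, via O-acylisourea 6 (not isolated), via peroxy acid 7 (not isolated)
Conditions: DCC (1.05 equiv), 30% aq H2O2 (0.52 equiv), DMAP (5 mol%), CH2Cl2, −15 to 0 °C, dark; filter, cold SiO2 plug, swap into toluene without drying down, use the same day
Reagents that add atoms: hydrogen peroxide, OO
Why: In this carbodiimide dehydration route to diacyl peroxides, the small α-nucleophile H2O2 opens hindered 6 to give 7, and 7 acylates on a second molecule of 6.

**Step 4**
Reactants: 9 5-propylbenzene-1,3-diol (divarinol)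
Product: 11 2,4-dihydroxy-6-propylbenzoic acid (divarinic acid), via magnesium chelate 10 (not isolated)
Conditions: MeOMgOCO2Me (2 M in DMF, 4 equiv), 120 °C, 2 h, N2; pour into ice-cold 2 M HCl
Reagents that add atoms: methoxymagnesium methyl carbonate, COC(=O)O[Mg]OC
Why: In this Stiles carboxylation (a Kolbe–Schmitt variant), the magnesium phenolate is carboxylated ortho to one OH and para to the other, as practised on 5-alkylresorcinols, and the six-membered chelate 10 holds the reversible carboxylation until cold acid frees 11.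

**Step 5**
Reactants: 8 bis(2,4-dimethoxy-6-pentylbenzoyl) peroxide; 11 2,4-dihydroxy-6-propylbenzoic acid
Product: 15 3-[(2,4-dimethoxy-6-pentylbenzoyl)oxy]-2,4-dihydroxy-6-propylbenzoic acid (target), via dicaesium salt 12 (not isolated), via aryl peroxyester 13 (not isolated), via cyclohexadienone 14 (not isolated)
Conditions: 11 (1.2 equiv), Cs2CO3 (3.5 equiv), DMF, 0 °C, 30 min, Ar; 8 (1.0 equiv) in toluene added dropwise, −20 to 0 °C, dark, 2 h; ice-cold 1 M HCl; chromatography (recovered 5 goes back to step 3)
Reagents that add atoms: none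
Why: Proposed new method: base-mediated C–H aroyloxylation of an unprotected resorcylic acid by a di-ortho-substituted diaroyl peroxide, in which the 4-phenolate of 12 cannot reach the shielded, twisted carbonyl carbons of 8 and so attacks a peroxide oxygen (SN2 at O, expelling the carboxylate of 5) to give 13, whose [3,3]-sigmatropic shift puts the former carbonyl oxygen on C3 rather than C5 because hydrogen bonding of the 2-OH to the carboxylate fixes double-bond character in C3–C4 (the same bias that sends Claisen shifts, nuclear alkylations and basic iodinations of resorcinol-type substrates to the carbon between the oxygens) and because C5 is flanked by the propyl group, after which 14 (one transient racemic sp3 carbon that is erased) tautomerises to 15 with the acyl group already on O3 and the hindered ester slow to migrate at low temperature; direct attack of C3 on the O–O bond gives the same 14, solid Cs2CO3 re-forms the phenolate without attacking 8, and the closest known reaction types are the ortho-benzoyloxylation of simple phenols with dibenzoyl peroxide, the α-benzoyloxylation of 1,3-dicarbonyl enolates and the Elbs persulfate oxidation, none of them shown on a free resorcylic acid or used to make a depside link.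

**Compound list**
1 | 1,3-dimethoxy-5-pentylbenzene | CCCCCc1cc(OC)cc(OC)c1 | starting material
2 | 2-bromo-1,5-dimethoxy-3-pentylbenzene | CCCCCc1cc(OC)cc(OC)c1Br | intermediate
3 | (2,4-dimethoxy-6-pentylphenyl)lithium | CCCCCc1cc(OC)cc(OC)c1[Li] | intermediate (not isolated)
4 | lithium 2,4-dimethoxy-6-pentylbenzoate | CCCCCc1cc(OC)cc(OC)c1C(=O)[O-].[Li+] | intermediate (not isolated)
5 | 2,4-dimethoxy-6-pentylbenzoic acid | CCCCCc1cc(OC)cc(OC)c1C(=O)O | intermediate
6 | O-(2,4-dimethoxy-6-pentylbenzoyl)-N,N'-dicyclohexylisourea | CCCCCc1cc(OC)cc(OC)c1C(=O)OC(=NC1CCCCC1)NC1CCCCC1 | intermediate (not isolated)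
7 | 2,4-dimethoxy-6-pentylperoxybenzoic acid | CCCCCc1cc(OC)cc(OC)c1C(=O)OO | intermediate (not isolated)
8 | bis(2,4-dimethoxy-6-pentylbenzoyl) peroxide | CCCCCc1cc(OC)cc(OC)c1C(=O)OOC(=O)c1c(CCCCC)cc(OC)cc1OC | intermediate
9 | 5-propylbenzene-1,3-diol | CCCc1cc(O)cc(O)c1 | starting material
10 | magnesium chelate of 2-oxido-4-hydroxy-6-propylbenzoate | CCCc1cc(O)cc2c1C(=O)O[Mg]O2 | intermediate (not isolated)
11 | 2,4-dihydroxy-6-propylbenzoic acid | CCCc1cc(O)cc(O)c1C(=O)O | intermediate
12 | dicaesium 2-hydroxy-4-oxido-6-propylbenzoate | CCCc1cc([O-])cc(O)c1C(=O)[O-].[Cs+].[Cs+] | intermediate (not isolated)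
13 | caesium 4-[(2,4-dimethoxy-6-pentylbenzoyl)peroxy]-2-hydroxy-6-propylbenzoate | CCCCCc1cc(OC)cc(OC)c1C(=O)OOc1cc(O)c(C(=O)[O-])c(CCC)c1.[Cs+] | intermediate (not isolated)
14 | caesium 3-[(2,4-dimethoxy-6-pentylbenzoyl)oxy]-2-hydroxy-4-oxo-6-propylcyclohexa-1,5-diene-1-carboxylate (racemic, transient) | CCCCCc1cc(OC)cc(OC)c1C(=O)OC1C(=O)C=C(CCC)C(C(=O)[O-])=C1O.[Cs+] | intermediate (not isolated)
15 | 3-[(2,4-dimethoxy-6-pentylbenzoyl)oxy]-2,4-dihydroxy-6-propylbenzoic acid (achiral) | CCCCCc1cc(OC)cc(OC)c1C(=O)Oc1c(O)cc(CCC)c(C(=O)O)c1O | target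

**Total step count:** 5. **Longest linear sequence:** 4 (steps 1, 2, 3, 5).

**Three steps most likely to fail**

**Step 5 (the proposed new step).**
- Risks:
  - Attack at C5 instead of C3.
  - Acyl transfer to O4, or O3-to-O4 migration in base.
  - Electron transfer followed by over-oxidation.
  - Exchange of the carboxylate with 8.
- Fallback (known chemistry only): it sets out from 11, takes in acid 5 on the way, and comes back to the route at 15. BnBr/KHCO3 in DMF alkylates only the carboxylate to give benzyl 2,4-dihydroxy-6-propylbenzoate F1. Rieche formylation (Cl2CHOMe, TiCl4, CH2Cl2, −10 °C) places the aldehyde between the two hydroxyls and gives benzyl 3-formyl-2,4-dihydroxy-6-propylbenzoate F2. BnBr/K2CO3 in DMF then gives benzyl 2,4-bis(benzyloxy)-3-formyl-6-propylbenzoate F3. Baeyer–Villiger (Dakin-type) oxidation with mCPBA in CH2Cl2 gives benzyl 2,4-bis(benzyloxy)-3-(formyloxy)-6-propylbenzoate F4. Brief K2CO3/MeOH cleaves this to benzyl 2,4-bis(benzyloxy)-3-hydroxy-6-propylbenzoate F5. Classical depside esterification of F5 with 5 (trifluoroacetic anhydride, toluene, rt) gives benzyl 2,4-bis(benzyloxy)-3-[(2,4-dimethoxy-6-pentylbenzoyl)oxy]-6-propylbenzoate F6. Neutral hydrogenolysis (H2, 10% Pd/C, EtOAc) removes the three benzyl groups and gives 15 without exposing the ester to base.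

**Step 3.**
- Risks:
  - N-acylurea formation from the hindered acid.
  - Ionic carboxy-inversion of the electron-rich peroxide.
- Fallback: it sets out from 5 and comes back at 8, replacing in-flask dehydration by a two-stage acyl halide displacement. (COCl)2 with catalytic DMF in CH2Cl2 at 0 °C gives 2,4-dimethoxy-6-pentylbenzoyl chloride F7. F7 is stirred with Na2O2 (0.5 equiv) in ice-cold water/toluene to give 8 in the organic layer. If 8 itself proves too labile, the step 5 fallback bypasses it.

**Step 4.**
- Risks:
  - Carboxylation between the two hydroxyls instead of at the wanted carbon.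
  - Decarboxylation during a warm acidic work-up.
- Fallback: it sets out from 9 and comes back at 11, installing the carbon at the aldehyde level. Vilsmeier–Haack formylation (POCl3, DMF, 0 °C to rt, then aqueous hydrolysis) goes para to one hydroxyl and gives 2,4-dihydroxy-6-propylbenzaldehyde F8. Lindgren–Pinnick oxidation (NaClO2, sulfamic acid as chlorine scavenger, aqueous dioxane, 0 °C) then gives 11.

**Further compounds**
F1 | step 5 | benzyl 2,4-dihydroxy-6-propylbenzoate | CCCc1cc(O)cc(O)c1C(=O)OCc1ccccc1
F2 | step 5 | benzyl 3-formyl-2,4-dihydroxy-6-propylbenzoate | CCCc1cc(O)c(C=O)c(O)c1C(=O)OCc1ccccc1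
F3 | step 5 | benzyl 2,4-bis(benzyloxy)-3-formyl-6-propylbenzoate | CCCc1cc(OCc2ccccc2)c(C=O)c(OCc2ccccc2)c1C(=O)OCc1ccccc1
F4 | step 5 | benzyl 2,4-bis(benzyloxy)-3-(formyloxy)-6-propylbenzoate | CCCc1cc(OCc2ccccc2)c(OC=O)c(OCc2ccccc2)c1C(=O)OCc1ccccc1
F5 | step 5 | benzyl 2,4-bis(benzyloxy)-3-hydroxy-6-propylbenzoate | CCCc1cc(OCc2ccccc2)c(O)c(OCc2ccccc2)c1C(=O)OCc1ccccc1
F6 | step 5 | benzyl 2,4-bis(benzyloxy)-3-[(2,4-dimethoxy-6-pentylbenzoyl)oxy]-6-propylbenzoate | CCCCCc1cc(OC)cc(OC)c1C(=O)Oc1c(OCc2ccccc2)cc(CCC)c(C(=O)OCc2ccccc2)c1OCc1ccccc1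
F7 | step 3 | 2,4-dimethoxy-6-pentylbenzoyl chloride | CCCCCc1cc(OC)cc(OC)c1C(=O)Cl
F8 | step 4 | 2,4-dihydroxy-6-propylbenzaldehyde | CCCc1cc(O)cc(O)c1C=O
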